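**Strategy.** The route rests on closing the C2–O1 bond of the 2,3-dihydrobenzofuran last. The key step unmasks two phenols with HF·pyridine: the 4-hydroxyphenyl group on C2 turns the C2 carbinol into a para-quinone methide, and the phenolic O1 on the enone-bearing benzo ring adds 5-exo, erasing the C2 epimer mixture and setting C2 trans to C3. The precursor is an open-chain 1,2,3,3-tetraaryl-propan-1-ol that already carries the finished oxolane ring and the chalcone. Its C3 and diarylmethine centres come from an aminocatalytic [4+2] annulation of an ortho-quinone methide; the oxolane comes from an auxiliary-controlled anti-aldol, a lactone alkylation and a Friedel–Crafts arylation.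

Key step: step 21

Remark: MOM = methoxymethyl, TBS = tert-butyldimethylsilyl; "fragment T" = the (2R,3R,4R,5S)-4-[2,4-bis(MOM-oxy)benzoyl]-3-[4-(MOM-oxy)benzyl]-5-[4-(MOM-oxy)phenyl]oxolan-2-yl group; the carbinol carbon of 21, the anomeric carbons of 14 and 26 and the C1 carbinol of 28, 29, 32 and 33 are carried as epimer mixtures because each becomes planar in a later step.

Step 1
Reactants: 1 4-bromobenzene-1,3-diol
Product: 2 1-bromo-2,4-bis(methoxymethoxy)benzene
Conditions: MeOCH2Cl (2.5 equiv), i-Pr2NEt, CH2Cl2, 0 → 23 °C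
Reagents that add atoms: chloromethyl methyl ether, COCCl
Why: O-alkylation of both phenols (Williamson type) gives acetal ethers that should survive the organometallic, Lewis-acid and fluoride steps ahead.

Step 2
Reactants: 3 (4S)-4-benzyl-1,3-oxazolidin-2-one; 4 methyl 4-chloro-4-oxobutanoate
Product: 5 methyl 4-[(4S)-4-benzyl-2-oxo-1,3-oxazolidin-3-yl]-4-oxobutanoate
Conditions: n-BuLi, THF, −78 °C; then 4, −78 → 0 °C
Reagents that add atoms: none
Why: N-acylation of the lithiated oxazolidinone by the acid chloride, which is far more electrophilic than the ester end; the auxiliary stereocentre is untouched.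

Step 3
Reactants: 5; 6 4-(methoxymethoxy)benzaldehyde
Product: 7 anti-aldol silyl ether, methyl (3R,4S)-3-[(4S)-4-benzyl-2-oxo-1,3-oxazolidine-3-carbonyl]-4-[4-(MOM-oxy)phenyl]-4-(trimethylsilyloxy)butanoate
Conditions: MgCl2 (20 mol %), Et3N, Me3SiCl, EtOAc, 23 °C
Reagents that add atoms: chlorotrimethylsilane, C[Si](C)(C)Cl
Why: Magnesium-halide-catalysed direct anti-aldol addition of an N-acyl oxazolidinone (soft enolisation, silyl trapping of the aldolate); the aldehyde should attack the chelated Z-enolate on the face away from the auxiliary benzyl group, which sets the α-centre (R), and the anti topology sets the silyloxy centre (S).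

Step 4
Reactants: 7
Product: 9 (2S,3R)-2-[4-(MOM-oxy)phenyl]-5-oxooxolane-3-carboxylic acid (2,3-cis), via hydroxy diacid 8 (not isolated)
Conditions: LiOH, H2O2, THF/H2O, 0 → 23 °C; aq. Na2SO3; then 1 M HCl to pH 2, 23 °C
Reagents that add atoms: hydrogen peroxide (acting as lithium hydroperoxide; one oxygen of the carboxyl group), OO
Why: Hydroperoxide cleaves the imide at the exocyclic carbonyl while hydroxide removes the methyl ester and the silyl ether, and on acidification the γ-hydroxy acid lactonises; both stereocentres are carried over unchanged, the anti-aldol relationship becoming 2,3-cis in the ring.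

Step 5
Reactants: 10 4-(hydroxymethyl)phenol
Product: 11 [4-(methoxymethoxy)phenyl]methanol
Conditions: MeOCH2Cl (1.1 equiv), K2CO3, acetone, 23 °C
Reagents that add atoms: chloromethyl methyl ether, COCCl
Why: Under carbonate conditions only the phenoxide is alkylated (Williamson etherification), leaving the benzylic alcohol free.

Step 6
Reactants: 11
Product: 12 1-(bromomethyl)-4-(methoxymethoxy)benzene
Conditions: CBr4, PPh3, CH2Cl2, 0 °C; used at once
Reagents that add atoms: carbon tetrabromide, BrC(Br)(Br)Br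
Why: Appel reaction converts the benzylic alcohol to the bromide under neutral conditions that should spare the acetal.

Step 7
Reactants: 9; 12
Product: 13 (2S,3R,4R)-4-[4-(MOM-oxy)benzyl]-2-[4-(MOM-oxy)phenyl]-5-oxooxolane-3-carboxylic acid
Conditions: LiN(SiMe3)2 (2.2 equiv), THF, −78 °C; then 12, −78 → −40 °C; aq. HCl to pH 3
Reagents that add atoms: none
Why: Alkylation of the lactone enolate within the carboxylate dianion; the benzyl group should enter on the ring face opposite to the neighbouring carboxylate and the aryl group, giving the 3,4-trans centre by substrate control.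

Step 8
Reactants: 13
Product: 14 (2S,3R,4R)-5-hydroxy-4-[4-(MOM-oxy)benzyl]-2-[4-(MOM-oxy)phenyl]oxolane-3-carboxylic acid
Conditions: i-Bu2AlH (3.2 equiv), CH2Cl2, −78 °C; aq. potassium sodium tartrate
Reagents that add atoms: none
Why: Partial reduction of the γ-lactone to the lactol through a tetrahedral aluminate that is stable at low temperature, the aluminium carboxylate being inert; the new anomeric centre is erased in step 9.

Step 9
Reactants: 14; 2
Product: 15 (2S,3R,4R,5R)-5-[5-bromo-2,4-bis(MOM-oxy)phenyl]-4-[4-(MOM-oxy)benzyl]-2-[4-(MOM-oxy)phenyl]oxolane-3-carboxylic acid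
Conditions: BF3·OEt2 (2 equiv), CH2Cl2, −78 → −30 °C
Reagents that add atoms: none
Why: Friedel–Crafts arylation of the cyclic oxocarbenium ion by the position of 2 that is para to one and ortho to the other oxygen; the aryl group should add anti to the adjacent benzyl group, and the 2,3-trans benzylic ether is also the thermodynamic isomer.

Step 10
Reactants: 15
Product: 16 (2S,3R,4R,5R)-5-[5-formyl-2,4-bis(MOM-oxy)phenyl]-4-[4-(MOM-oxy)benzyl]-2-[4-(MOM-oxy)phenyl]oxolane-3-carboxylic acid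
Conditions: n-BuLi (2.2 equiv), THF, −78 °C; then DMF, −78 → 0 °C; aq. NH4Cl
Reagents that add atoms: N,N-dimethylformamide, CN(C)C=O
Why: Deprotonation of the acid, then bromine–lithium exchange and formylation of the aryllithium by DMF; the lithium carboxylate is inert at this temperature and no stereocentre is involved.

Step 11
Reactants: 16; 2
Product: 18 5-(fragment T)-2,4-bis(MOM-oxy)benzaldehyde, via acid chloride 17 (not isolated)
Conditions: 1-chloro-N,N,2-trimethylprop-1-en-1-amine, CH2Cl2, 0 °C; then ArZnCl [from 2, n-BuLi, ZnCl2, THF, −78 → 0 °C], Pd(PPh3)4 (5 mol %), THF, 0 → 23 °C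
Reagents that add atoms: none
Why: Acid chloride formation under neutral conditions followed by Negishi acylation on zerovalent palladium; the arylzinc should spare the aldehyde, and no base is present that could enolise the centre next to the new ketone.

Step 12
Reactants: 19 benzene-1,3-diol
Product: 20 3-(methoxymethoxy)phenol
Conditions: MeOCH2Cl (1.0 equiv), K2CO3, acetone, 23 °C; mono-ether separated from the bis-ether
Reagents that add atoms: chloromethyl methyl ether, COCCl
Why: Statistical mono-alkylation of a symmetrical diphenol (Williamson etherification).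

Step 13
Reactants: 18; 20
Product: 21 [2-hydroxy-4-(MOM-oxy)phenyl][2,4-bis(MOM-oxy)-5-(fragment T)phenyl]methanol
Conditions: 20, EtMgBr, Et2O, 0 °C; solvent exchange to CH2Cl2; then 18, 23 °C
Reagents that add atoms: none
Why: ortho-Selective hydroxyalkylation of the magnesium phenolate by the aldehyde through a six-membered chelate, at the less hindered ortho position para to the acetal ether; the phenolate is too weak a base to enolise the ketone, and the new carbinol centre is left uncontrolled because it becomes the methide carbon in step 16.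

Step 14
Reactants: 22 4-bromo-2-(prop-2-en-1-yl)phenol
Product: 23 [4-bromo-2-(prop-2-en-1-yl)phenoxy](tert-butyl)dimethylsilane
Conditions: t-BuMe2SiCl, imidazole, DMF, 23 °C
Reagents that add atoms: tert-butyldimethylsilyl chloride, CC(C)(C)[Si](C)(C)Cl
Why: Silylation gives the phenol a protecting group that is orthogonal to the acetal ethers and is removed by fluoride in the key step.

Step 15
Reactants: 23
Product: 24 2-[5-bromo-2-(TBS-oxy)phenyl]acetaldehyde
Conditions: O3, CH2Cl2, −78 °C; then PPh3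
Reagents that add atoms: ozone, [O-][O+]=O
Why: Ozonolysis of the terminal alkene with reductive work-up gives the arylacetaldehyde.

Step 16
Reactants: 21; 24
Product: 26 (3S,4R)-3-[5-bromo-2-(TBS-oxy)phenyl]-4-[2,4-bis(MOM-oxy)-5-(fragment T)phenyl]-7-(MOM-oxy)-3,4-dihydro-2H-chromen-2-ol, via ortho-quinone methide 25 (not isolated)
Conditions: (S)-α,α-diphenylprolinol trimethylsilyl ether (20 mol %), PhCO2H (20 mol %), CH2Cl2, 23 °C
Reagents that add atoms: none
Why: Aminocatalytic formal [4+2] annulation (enamine Michael addition to the ortho-quinone methide formed by acid-promoted dehydration, then hemiacetalisation); the (S)-catalyst shields one enamine face and so sets C3, the synclinal approach gives the diarylmethine centre, and the 3,4-trans lactol is also the thermodynamic one.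

Step 17
Reactants: 26; 27 (4-bromophenoxy)(tert-butyl)dimethylsilane
Product: 28 (2S,3R)-2-[5-bromo-2-(TBS-oxy)phenyl]-1-[4-(TBS-oxy)phenyl]-3-[2-hydroxy-4-(MOM-oxy)phenyl]-3-[2,4-bis(MOM-oxy)-5-(fragment T)phenyl]propan-1-ol
Conditions: 27, n-BuLi, THF, −78 °C; ClTi(OiPr)3; then 26, −78 → 0 °C
Reagents that add atoms: none
Why: Chemoselective 1,2-addition of a non-basic aryltitanium triisopropoxide to the open aldehyde form of the lactol, which should leave the hindered diaryl ketone and its α-centre alone; the new carbinol centre is uncontrolled and is erased in step 21.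

Step 18
Reactants: 28
Product: 29 (2S,3R)-2-[5-bromo-2-(TBS-oxy)phenyl]-1-[4-(TBS-oxy)phenyl]-3-[2,4-bis(MOM-oxy)phenyl]-3-[2,4-bis(MOM-oxy)-5-(fragment T)phenyl]propan-1-ol
Conditions: MeOCH2Cl (1.3 equiv), i-Pr2NEt, CH2Cl2, 0 °C
Reagents that add atoms: chloromethyl methyl ether, COCCl
Why: The phenol is alkylated far faster than the hindered secondary benzylic alcohol (Williamson etherification), which removes the only oxygen nucleophile that could compete with O1 in step 21.

Step 19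
Reactants: 2; 30 N-methoxy-N-methylprop-2-enamide
Product: 31 1-[2,4-bis(methoxymethoxy)phenyl]prop-2-en-1-one
Conditions: n-BuLi, THF, −78 °C; then 30; cold aq. NH4Cl
Reagents that add atoms: none
Why: Bromine–lithium exchange and acylation by the N-methoxy-N-methylamide, whose chelated tetrahedral adduct stops the addition at the ketone stage.

Step 20
Reactants: 29; 31
Product: 32 (2E)-1-[2,4-bis(MOM-oxy)phenyl]-3-[4-(TBS-oxy)-3-{(2S,3R)-1-hydroxy-1-[4-(TBS-oxy)phenyl]-3-[2,4-bis(MOM-oxy)phenyl]-3-[2,4-bis(MOM-oxy)-5-(fragment T)phenyl]propan-2-yl}phenyl]prop-2-en-1-one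
Conditions: Pd(OAc)2 (5 mol %), P(o-tol)3 (10 mol %), Et3N, MeCN, 80 °C
Reagents that add atoms: none
Why: Heck reaction of the aryl bromide with the aryl vinyl ketone; syn insertion and syn β-hydride elimination should give the E-enone, and no stereocentre is involved.

Step 21
Reactants: 32
Product: 35 (2E)-1-[2,4-bis(MOM-oxy)phenyl]-3-[(2S,3S)-3-{(R)-[2,4-bis(MOM-oxy)phenyl][2,4-bis(MOM-oxy)-5-(fragment T)phenyl]methyl}-2-(4-hydroxyphenyl)-2,3-dihydro-1-benzofuran-5-yl]prop-2-en-1-one, via bis-phenol carbinol 33 (not isolated), via para-quinone methide 34 (not isolated)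
Conditions: HF·pyridine, THF, 0 → 23 °C
Reagents that add atoms: none
Why: HF·pyridine cleaves the two aryl silyl ethers (33), the 4-hydroxybenzylic carbinol then loses water in the weakly acidic medium to give para-quinone methide 34, and the ortho phenol O1 adds to the methide carbon with rearomatisation. The closest known reaction type is the acid- or quinone-methide-mediated cyclisation of 1-(4-hydroxyphenyl)-2-(2-hydroxyaryl)alkan-1-ols to trans-2-aryl-2,3-dihydrobenzofurans used for 8–5′ neolignans. The ring closes in 5-exo-trig mode (O1 onto C2), forming only the O1–C2 bond. The new stereocentre C2 is controlled by the existing C3 centre: the aryl group should take the face anti to the bulky diarylmethyl group on C3, the addition is reversible so trans is also the thermodynamic isomer, and both carbinol epimers converge through planar 34. The step needs O1 (5-exo) to win over the ortho oxygen of the neighbouring 2,4-dioxygenated ring (6-exo), which is secured because that oxygen is an acetal ether whereas O1 is a free phenol. It also needs the oxolane benzylic ethers and the ketone α-centre to survive, which the weakly acidic, base-free fluoride medium should allow.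

Step 22
Reactants: 35
Product: 36 the target (CNP0225254.5)
Conditions: Me3SiOTf, 2,2'-bipyridyl, CH2Cl2/MeCN, 0 °C; then H2O
Reagents that add atoms: none
Why: The ten aryl methoxymethyl ethers are converted under buffered, non-protic conditions into pyridinium acetals and silyl ethers that hydrolyse on adding water; this avoids the strong protic acid that could ionise the benzylic ethers of the oxolane and dihydrobenzofuran, and the base that could enolise the ketone α-centre.

**Compound list**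

1 | 4-bromobenzene-1,3-diol | Oc1ccc(Br)c(O)c1 | starting material
2 | 1-bromo-2,4-bis(methoxymethoxy)benzene | COCOc1ccc(Br)c(OCOC)c1 | intermediate
3 | (4S)-4-benzyl-1,3-oxazolidin-2-one | O=C1N[C@@H](Cc2ccccc2)CO1 | starting material
4 | methyl 4-chloro-4-oxobutanoate | COC(=O)CCC(Cl)=O | starting material
5 | methyl 4-[(4S)-4-benzyl-2-oxo-1,3-oxazolidin-3-yl]-4-oxobutanoate | COC(=O)CCC(=O)N1C(=O)OC[C@@H]1Cc1ccccc1 | intermediate
6 | 4-(methoxymethoxy)benzaldehyde | O=Cc1ccc(OCOC)cc1 | starting material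
7 | methyl (3R,4S)-3-[(4S)-4-benzyl-2-oxo-1,3-oxazolidine-3-carbonyl]-4-[4-(methoxymethoxy)phenyl]-4-(trimethylsilyloxy)butanoate | COC(=O)C[C@@H](C(=O)N1C(=O)OC[C@@H]1Cc1ccccc1)[C@H](O[Si](C)(C)C)c1ccc(OCOC)cc1 | intermediate
8 | (2R)-2-{(S)-hydroxy[4-(methoxymethoxy)phenyl]methyl}butanedioic acid | OC(=O)C[C@@H](C(=O)O)[C@H](O)c1ccc(OCOC)cc1 | intermediate
9 | (2S,3R)-2-[4-(methoxymethoxy)phenyl]-5-oxooxolane-3-carboxylic acid | O=C1C[C@@H](C(=O)O)[C@@H](c2ccc(OCOC)cc2)O1 | intermediate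
10 | 4-(hydroxymethyl)phenol | OCc1ccc(O)cc1 | starting material
11 | [4-(methoxymethoxy)phenyl]methanol | COCOc1ccc(CO)cc1 | intermediate
12 | 1-(bromomethyl)-4-(methoxymethoxy)benzene | COCOc1ccc(CBr)cc1 | intermediate
13 | (2S,3R,4R)-4-[4-(methoxymethoxy)benzyl]-2-[4-(methoxymethoxy)phenyl]-5-oxooxolane-3-carboxylic acid | O=C1[C@H](Cc2ccc(OCOC)cc2)[C@@H](C(=O)O)[C@@H](c2ccc(OCOC)cc2)O1 | intermediate
14 | (2S,3R,4R)-5-hydroxy-4-[4-(methoxymethoxy)benzyl]-2-[4-(methoxymethoxy)phenyl]oxolane-3-carboxylic acid (anomers) | OC1[C@H](Cc2ccc(OCOC)cc2)[C@@H](C(=O)O)[C@@H](c2ccc(OCOC)cc2)O1 | intermediate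
15 | (2S,3R,4R,5R)-5-[5-bromo-2,4-bis(methoxymethoxy)phenyl]-4-[4-(methoxymethoxy)benzyl]-2-[4-(methoxymethoxy)phenyl]oxolane-3-carboxylic acid | COCOc1cc(OCOC)c(cc1Br)[C@@H]1O[C@H](c2ccc(OCOC)cc2)[C@H](C(=O)O)[C@H]1Cc1ccc(OCOC)cc1 | intermediate
16 | (2S,3R,4R,5R)-5-[5-formyl-2,4-bis(methoxymethoxy)phenyl]-4-[4-(methoxymethoxy)benzyl]-2-[4-(methoxymethoxy)phenyl]oxolane-3-carboxylic acid | COCOc1cc(OCOC)c(cc1C=O)[C@@H]1O[C@H](c2ccc(OCOC)cc2)[C@H](C(=O)O)[C@H]1Cc1ccc(OCOC)cc1 | intermediate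
17 | (2S,3R,4R,5R)-5-[5-formyl-2,4-bis(methoxymethoxy)phenyl]-4-[4-(methoxymethoxy)benzyl]-2-[4-(methoxymethoxy)phenyl]oxolane-3-carbonyl chloride | COCOc1cc(OCOC)c(cc1C=O)[C@@H]1O[C@H](c2ccc(OCOC)cc2)[C@H](C(Cl)=O)[C@H]1Cc1ccc(OCOC)cc1 | intermediate
18 | 5-{(2R,3R,4R,5S)-4-[2,4-bis(methoxymethoxy)benzoyl]-3-[4-(methoxymethoxy)benzyl]-5-[4-(methoxymethoxy)phenyl]oxolan-2-yl}-2,4-bis(methoxymethoxy)benzaldehyde | COCOc1cc(OCOC)c(cc1C=O)[C@@H]1O[C@H](c2ccc(OCOC)cc2)[C@H](C(=O)c2ccc(OCOC)cc2OCOC)[C@H]1Cc1ccc(OCOC)cc1 | intermediate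
19 | benzene-1,3-diol | Oc1cccc(O)c1 | starting material
20 | 3-(methoxymethoxy)phenol | COCOc1cccc(O)c1 | intermediate
21 | [2-hydroxy-4-(MOM-oxy)phenyl][2,4-bis(MOM-oxy)-5-(fragment T)phenyl]methanol (carbinol epimers) | COCOc1cc(OCOC)c(cc1C(O)c1ccc(OCOC)cc1O)[C@@H]1O[C@H](c2ccc(OCOC)cc2)[C@H](C(=O)c2ccc(OCOC)cc2OCOC)[C@H]1Cc1ccc(OCOC)cc1 | intermediate
22 | 4-bromo-2-(prop-2-en-1-yl)phenol | C=CCc1cc(Br)ccc1O | starting material
23 | [4-bromo-2-(prop-2-en-1-yl)phenoxy](tert-butyl)dimethylsilane | C=CCc1cc(Br)ccc1O[Si](C)(C)C(C)(C)C | intermediate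
24 | 2-[5-bromo-2-(tert-butyldimethylsilyloxy)phenyl]acetaldehyde | O=CCc1cc(Br)ccc1O[Si](C)(C)C(C)(C)C | intermediate
25 | (6E)-6-{[2,4-bis(MOM-oxy)-5-(fragment T)phenyl]methylidene}-3-(methoxymethoxy)cyclohexa-2,4-dien-1-one | O=C1C=C(OCOC)C=C\C1=C/c1cc([C@@H]2O[C@H](c3ccc(OCOC)cc3)[C@H](C(=O)c3ccc(OCOC)cc3OCOC)[C@H]2Cc2ccc(OCOC)cc2)c(OCOC)cc1OCOC | intermediate
26 | (3S,4R)-3-[5-bromo-2-(TBS-oxy)phenyl]-4-[2,4-bis(MOM-oxy)-5-(fragment T)phenyl]-7-(MOM-oxy)-3,4-dihydro-2H-chromen-2-ol (3,4-trans; anomers) | OC1Oc2cc(OCOC)ccc2[C@H](c2cc([C@@H]3O[C@H](c4ccc(OCOC)cc4)[C@H](C(=O)c4ccc(OCOC)cc4OCOC)[C@H]3Cc3ccc(OCOC)cc3)c(OCOC)cc2OCOC)[C@H]1c1cc(Br)ccc1O[Si](C)(C)C(C)(C)C | intermediate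
27 | (4-bromophenoxy)(tert-butyl)dimethylsilane | CC(C)(C)[Si](C)(C)Oc1ccc(Br)cc1 | starting material
28 | (2S,3R)-2-[5-bromo-2-(TBS-oxy)phenyl]-1-[4-(TBS-oxy)phenyl]-3-[2-hydroxy-4-(MOM-oxy)phenyl]-3-[2,4-bis(MOM-oxy)-5-(fragment T)phenyl]propan-1-ol (C1 epimers) | CC(C)(C)[Si](C)(C)Oc1ccc(Br)cc1[C@H]([C@H](c1ccc(OCOC)cc1O)c1cc([C@@H]2O[C@H](c3ccc(OCOC)cc3)[C@H](C(=O)c3ccc(OCOC)cc3OCOC)[C@H]2Cc2ccc(OCOC)cc2)c(OCOC)cc1OCOC)C(O)c1ccc(O[Si](C)(C)C(C)(C)C)cc1 | intermediate
29 | (2S,3R)-2-[5-bromo-2-(TBS-oxy)phenyl]-1-[4-(TBS-oxy)phenyl]-3-[2,4-bis(MOM-oxy)phenyl]-3-[2,4-bis(MOM-oxy)-5-(fragment T)phenyl]propan-1-ol (C1 epimers) | CC(C)(C)[Si](C)(C)Oc1ccc(Br)cc1[C@H]([C@H](c1ccc(OCOC)cc1OCOC)c1cc([C@@H]2O[C@H](c3ccc(OCOC)cc3)[C@H](C(=O)c3ccc(OCOC)cc3OCOC)[C@H]2Cc2ccc(OCOC)cc2)c(OCOC)cc1OCOC)C(O)c1ccc(O[Si](C)(C)C(C)(C)C)cc1 | intermediate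
30 | N-methoxy-N-methylprop-2-enamide | C=CC(=O)N(C)OC | starting material
31 | 1-[2,4-bis(methoxymethoxy)phenyl]prop-2-en-1-one | C=CC(=O)c1ccc(OCOC)cc1OCOC | intermediate
32 | (2E)-1-[2,4-bis(MOM-oxy)phenyl]-3-[4-(TBS-oxy)-3-{(2S,3R)-1-hydroxy-1-[4-(TBS-oxy)phenyl]-3-[2,4-bis(MOM-oxy)phenyl]-3-[2,4-bis(MOM-oxy)-5-(fragment T)phenyl]propan-2-yl}phenyl]prop-2-en-1-one (carbinol epimers) | CC(C)(C)[Si](C)(C)Oc1ccc(/C=C/C(=O)c2ccc(OCOC)cc2OCOC)cc1[C@H]([C@H](c1ccc(OCOC)cc1OCOC)c1cc([C@@H]2O[C@H](c3ccc(OCOC)cc3)[C@H](C(=O)c3ccc(OCOC)cc3OCOC)[C@H]2Cc2ccc(OCOC)cc2)c(OCOC)cc1OCOC)C(O)c1ccc(O[Si](C)(C)C(C)(C)C)cc1 | intermediate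
33 | compound 32 with both silyloxy groups replaced by hydroxy groups (bis-phenol carbinol, carbinol epimers) | Oc1ccc(/C=C/C(=O)c2ccc(OCOC)cc2OCOC)cc1[C@H]([C@H](c1ccc(OCOC)cc1OCOC)c1cc([C@@H]2O[C@H](c3ccc(OCOC)cc3)[C@H](C(=O)c3ccc(OCOC)cc3OCOC)[C@H]2Cc2ccc(OCOC)cc2)c(OCOC)cc1OCOC)C(O)c1ccc(O)cc1 | intermediate
34 | para-quinone methide formed from 33 by loss of water: the carbinol carbon is now the exocyclic methylidene carbon of a cyclohexa-2,5-dien-1-one, other centres as in 33 | Oc1ccc(/C=C/C(=O)c2ccc(OCOC)cc2OCOC)cc1[C@H]([C@H](c1ccc(OCOC)cc1OCOC)c1cc([C@@H]2O[C@H](c3ccc(OCOC)cc3)[C@H](C(=O)c3ccc(OCOC)cc3OCOC)[C@H]2Cc2ccc(OCOC)cc2)c(OCOC)cc1OCOC)C=C1C=CC(=O)C=C1 | intermediate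
35 | (2E)-1-[2,4-bis(MOM-oxy)phenyl]-3-[(2S,3S)-3-{(R)-[2,4-bis(MOM-oxy)phenyl][2,4-bis(MOM-oxy)-5-(fragment T)phenyl]methyl}-2-(4-hydroxyphenyl)-2,3-dihydro-1-benzofuran-5-yl]prop-2-en-1-one | O=C(/C=C/c1ccc2c(c1)[C@H]([C@H](c1ccc(OCOC)cc1OCOC)c1cc([C@@H]3O[C@H](c4ccc(OCOC)cc4)[C@H](C(=O)c4ccc(OCOC)cc4OCOC)[C@H]3Cc3ccc(OCOC)cc3)c(OCOC)cc1OCOC)[C@@H](c1ccc(O)cc1)O2)c1ccc(OCOC)cc1OCOC | intermediate
36 | (2E)-1-(2,4-dihydroxyphenyl)-3-[(2S,3S)-3-{(R)-(2,4-dihydroxyphenyl)[5-((2R,3R,4R,5S)-4-(2,4-dihydroxybenzoyl)-3-(4-hydroxybenzyl)-5-(4-hydroxyphenyl)oxolan-2-yl)-2,4-dihydroxyphenyl]methyl}-2-(4-hydroxyphenyl)-2,3-dihydro-1-benzofuran-5-yl]prop-2-en-1-one (CNP0225254.5) | O=C(/C=C/c1ccc2c(c1)[C@H]([C@H](c1ccc(O)cc1O)c1cc([C@@H]3O[C@H](c4ccc(O)cc4)[C@H](C(=O)c4ccc(O)cc4O)[C@H]3Cc3ccc(O)cc3)c(O)cc1O)[C@@H](c1ccc(O)cc1)O2)c1ccc(O)cc1O | target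

**Step count and risks**

Total step count: 22. Longest linear sequence: 15 steps (steps 2, 3, 4, 7, 8, 9, 10, 11, 13, 16, 17, 18, 20, 21, 22).

The three steps most likely to fail:

Step 21 (key step). The carbinol may ionise too slowly in the weakly acidic fluoride medium. The quinone methide may be captured by fluoride, by water, or 6-exo by the neighbouring acetal-protected oxygen with loss of that acetal. Prolonged acid exposure may epimerise the oxolane benzylic carbons. The fallback sets out from 29 and moves the ring closure before the Heck reaction, using a better leaving group and a fluoride trigger. Acetylation of the carbinol (Ac2O, pyridine, 0 °C) should give the C1 acetate of 29 F1. Bu4NF buffered with AcOH in THF at 0 °C should strip both silyl ethers; the para-phenoxide then expels acetate (1,6-elimination) and the ortho-phenoxide closes 5-exo to the (2S,3S)-5-bromo-2-(4-hydroxyphenyl)-2,3-dihydrobenzofuran F2. Heck reaction of F2 with 31 under the conditions of step 20 comes back to the route at 35.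

Step 16. The bulky ortho-quinone methide may react slowly with the enamine, so that self-aldol of 24 and reversible Michael addition erode the facial selectivity.

Step 9. Arylation by the bromine-deactivated arene 2 may be slow, leaving time for loss of acetal groups under BF3 or for elimination of the oxocarbenium ion to a dihydrofuran. The fallback sets out from 14 and introduces the halogen after the arylation. Friedel–Crafts arylation with the more nucleophilic 1,3-bis(methoxymethoxy)benzene (the bis-ether co-formed in step 12; BF3·OEt2, CH2Cl2, −78 °C) should give the bromine-free aryl oxolane acid F3. Bromination with N-bromosuccinimide in MeCN at 0 °C, para to one and ortho to the other oxygen of the most electron-rich ring, comes back to the route at 15.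

Further compounds
F1 | step 21 | C1 acetate of 29 | CC(C)(C)[Si](C)(C)Oc1ccc(Br)cc1[C@H]([C@H](c1ccc(OCOC)cc1OCOC)c1cc([C@@H]2O[C@H](c3ccc(OCOC)cc3)[C@H](C(=O)c3ccc(OCOC)cc3OCOC)[C@H]2Cc2ccc(OCOC)cc2)c(OCOC)cc1OCOC)C(OC(C)=O)c1ccc(O[Si](C)(C)C(C)(C)C)cc1
F2 | step 21 | 4-[(2S,3S)-5-bromo-3-{(R)-[2,4-bis(MOM-oxy)phenyl][2,4-bis(MOM-oxy)-5-(fragment T)phenyl]methyl}-2,3-dihydro-1-benzofuran-2-yl]phenol | Brc1ccc2c(c1)[C@H]([C@H](c1ccc(OCOC)cc1OCOC)c1cc([C@@H]3O[C@H](c4ccc(OCOC)cc4)[C@H](C(=O)c4ccc(OCOC)cc4OCOC)[C@H]3Cc3ccc(OCOC)cc3)c(OCOC)cc1OCOC)[C@@H](c1ccc(O)cc1)O2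
F3 | step 9 | (2S,3R,4R,5R)-5-[2,4-bis(methoxymethoxy)phenyl]-4-[4-(methoxymethoxy)benzyl]-2-[4-(methoxymethoxy)phenyl]oxolane-3-carboxylic acid | COCOc1ccc(c(OCOC)c1)[C@@H]1O[C@H](c2ccc(OCOC)cc2)[C@H](C(=O)O)[C@H]1Cc1ccc(OCOC)cc1
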